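**Retrosynthetic overview**
Leoligin is a 2,3-trans-3,4-cis tetrahydrofuran (O1, C2 aryl, C3, C4, C5). C3 carries the oxygenated carbon C9 and its neighbour C4 carries the benzylic carbon C7'. The plan rests on this adjacent pair, a CH2O arm and an ArCH2 arm across the C3–C4 bond.
The angelate is attached last at C9–OH (Mitsunobu), and the C4 centre comes from hydrogenation of a C4=C7' benzylidene.
The C3–C4 bond and the only ring form together. Cp2TiCl opens a terminal C3–C9 oxirane to the C3 radical, which closes 5-exo-dig on the C4≡C7' aryl alkyne tethered through C2–O1–C5.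
The epoxy ether comes from O1–C5 etherification of lipase-resolved (S)-aryl vinyl carbinol (veratraldehyde, vinyl Grignard) with the aryl propargyl bromide (4-iodoveratrole, propargyl alcohol), followed by epoxidation.

Key step: step 7

Assumption: the two oxirane epimers of 11 and the two alkene isomers of 13 are carried on unseparated, because each pair converges on one product in the following step.

Step 1
Reactants: 1 4-iodoveratrole; 2 propargyl alcohol
Product: 3 3-(3,4-dimethoxyphenyl)prop-2-yn-1-ol
Conditions: PdCl2(PPh3)2 (2 mol%), CuI (4 mol%), Et3N, THF, rt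
Reagents that add atoms: none
Why: Sonogashira coupling; the aryl iodide adds oxidatively to zerovalent palladium at room temperature and the copper acetylide of the unprotected alcohol transmetallates, so no protecting group is needed.

Step 2
Reactants: 3 3-(3,4-dimethoxyphenyl)prop-2-yn-1-ol
Product: 4 4-(3-bromoprop-1-yn-1-yl)-1,2-dimethoxybenzene
Conditions: CBr4, PPh3, CH2Cl2, 0 °C
Reagents that add atoms: carbon tetrabromide, BrC(Br)(Br)Br
Why: Appel reaction; bromide displaces the primary propargylic alcohol through its alkoxyphosphonium ion under neutral conditions, which spare the electron-rich arene and the alkyne.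

Step 3
Reactants: 5 veratraldehyde
Product: 7 rac-1-(3,4-dimethoxyphenyl)prop-2-en-1-ol, via bromomagnesium alkoxide 6 (not isolated)
Conditions: vinylmagnesium bromide, THF, 0 °C; then sat. aq. NH4Cl
Reagents that add atoms: vinylmagnesium bromide, C=C[Mg]Br
Why: Grignard 1,2-addition to a non-enolisable aromatic aldehyde gives the future C2 centre as a racemate, and the mild NH4Cl quench avoids acid-promoted 1,3-transposition of the electron-rich aryl vinyl carbinol.

Step 4
Reactants: 7 rac-1-(3,4-dimethoxyphenyl)prop-2-en-1-ol
Product: 8 (S)-1-(3,4-dimethoxyphenyl)prop-2-en-1-ol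
Conditions: Amano lipase PS (Burkholderia cepacia), vinyl acetate, MTBE, 30 °C, stopped just past half conversion; chromatography
Reagents that add atoms: none
Why: Lipase-catalysed kinetic resolution by irreversible transesterification; under the Kazlauskas size rule (aryl large, vinyl medium) the (R)-alcohol is acetylated fast, so the (S)-alcohol with the C2 configuration of the target is left behind and is separated from the ester.

Step 5
Reactants: 8 (S)-1-(3,4-dimethoxyphenyl)prop-2-en-1-ol; 4 4-(3-bromoprop-1-yn-1-yl)-1,2-dimethoxybenzene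
Product: 10 4-[(1S)-1-{[3-(3,4-dimethoxyphenyl)prop-2-yn-1-yl]oxy}prop-2-en-1-yl]-1,2-dimethoxybenzene, via sodium alkoxide 9 (not isolated)
Conditions: NaH, THF/DMF, 0 °C; then 4, Bu4NI (cat.), 0 °C to rt
Reagents that add atoms: none
Why: Williamson ether synthesis; the alkoxide attacks the primary propargylic bromide by SN2 to form O1–C5, and the C2–O bond is not touched, so the configuration is retained.

Step 6
Reactants: 10 4-[(1S)-1-{[3-(3,4-dimethoxyphenyl)prop-2-yn-1-yl]oxy}prop-2-en-1-yl]-1,2-dimethoxybenzene
Product: 11 2-[(R)-(3,4-dimethoxyphenyl){[3-(3,4-dimethoxyphenyl)prop-2-yn-1-yl]oxy}methyl]oxirane (both oxirane epimers)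
Conditions: mCPBA (excess), CH2Cl2/aq. phosphate buffer (pH 7.5), 0 °C to rt
Reagents that add atoms: mCPBA, OOC(=O)c1cccc(Cl)c1
Why: Prilezhaev epoxidation; peracids attack alkenes far faster than alkynes, the buffer keeps the benzylic ether from ionising, and the uncontrolled oxirane centre does not matter because step 7 erases it (the benzylic descriptor changes from S to R by priority only).

Step 7
Reactants: 11 2-[(R)-(3,4-dimethoxyphenyl){[3-(3,4-dimethoxyphenyl)prop-2-yn-1-yl]oxy}methyl]oxirane
Product: 13 [(2S,3R)-4-(3,4-dimethoxybenzylidene)-2-(3,4-dimethoxyphenyl)tetrahydrofuran-3-yl]methanol (alkene isomer mixture), via Cp2Ti(Cl) alkoxide 12 (not isolated)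
Conditions: Cp2TiCl2 (2.5 equiv), Zn dust, THF, rt, green Cp2TiCl solution added slowly to dilute 11 in THF under Ar; then aq. NaH2PO4
Reagents that add atoms: none
Why: Cp2TiCl (trivalent titanium, made from Cp2TiCl2 and Zn) binds the oxirane oxygen and passes one electron to it, so the C3–O bond breaks and leaves the secondary C3 radical with C9 held as a tetravalent titanium alkoxide; the monosubstituted oxirane secures this regiochemistry, since the alternative is a primary radical. The C3 radical adds to alkyne carbon C4 in a 5-exo-dig closure that forms C3–C4 and the ring O1–C2–C3–C4–C5, and both the three-atom C2–O1–C5 tether and the aryl group, which stabilises the vinyl radical at C7', favour exo over 6-endo attack. The C7' vinyl radical takes a hydrogen atom from THF (or is caught by a second Cp2TiCl and protonated in the quench), which gives alkoxide 12 as an alkene isomer mixture and alcohol 13 after hydrolysis. The closest known reaction type is the titanocene-mediated reductive cyclisation of epoxy propargyl ethers to 3-hydroxymethyl-4-alkylidene tetrahydrofurans (Nugent–RajanBabu epoxide opening). C3 is the only new stereocentre and is controlled by C2: in the chair-like transition state the C2 aryl group and the C3 CH2O[Ti] arm both sit pseudo-equatorial, which gives the 2,3-trans (2S,3R) ring, and both oxirane epimers converge because C3 passes through a planar radical. The step needs ring closure to outrun capture of the C3 radical by a second titanium centre (which would end in deoxygenation back to 10), and this is served by the short oxygen-containing tether, the aryl-activated alkyne and the slow addition of the reagent.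

Step 8
Reactants: 13 [(2S,3R)-4-(3,4-dimethoxybenzylidene)-2-(3,4-dimethoxyphenyl)tetrahydrofuran-3-yl]methanol
Product: 14 [(2S,3R,4R)-4-(3,4-dimethoxybenzyl)-2-(3,4-dimethoxyphenyl)tetrahydrofuran-3-yl]methanol (lariciresinol dimethyl ether)
Conditions: H2 (1 atm), Pd/C (10 wt% Pd), EtOAc, rt, stopped after one equivalent of H2
Reagents that add atoms: none
Why: Heterogeneous catalytic hydrogenation (syn addition); the alkene should adsorb through the face opposite the adjacent C3 hydroxymethyl arm, which allylic strain against the benzylidene pushes pseudo-axial, so hydrogen reaches C4 trans to C9 and the benzyl group ends cis to it (4R), both alkene isomers give the same centre, and the neutral solvent and low pressure protect the benzylic C2–O1 bond.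

Step 9
Reactants: 14 [(2S,3R,4R)-4-(3,4-dimethoxybenzyl)-2-(3,4-dimethoxyphenyl)tetrahydrofuran-3-yl]methanol; 15 angelic acid
Product: 16 leoligin
Conditions: PPh3, DIAD, THF, 0 °C to rt
Reagents that add atoms: none
Why: Mitsunobu esterification; the primary C9 alcohol is activated as its alkoxyphosphonium ion and displaced by angelate, so the acid is never converted into an acylating agent, its Z double bond has no pathway to the tiglate, and no stereocentre is involved because C9 is a CH2 group.

**Compound list**
1 | 4-iodoveratrole (4-iodo-1,2-dimethoxybenzene) | COc1ccc(I)cc1OC | starting material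
2 | propargyl alcohol | C#CCO | starting material
3 | 3-(3,4-dimethoxyphenyl)prop-2-yn-1-ol | COc1ccc(C#CCO)cc1OC | intermediate
4 | 4-(3-bromoprop-1-yn-1-yl)-1,2-dimethoxybenzene | COc1ccc(C#CCBr)cc1OC | intermediate
5 | veratraldehyde (3,4-dimethoxybenzaldehyde) | COc1ccc(C=O)cc1OC | starting material
6 | bromomagnesium 1-(3,4-dimethoxyphenyl)prop-2-en-1-olate, racemic (not isolated) | C=CC(O[Mg]Br)c1ccc(OC)c(OC)c1 | intermediate
7 | rac-1-(3,4-dimethoxyphenyl)prop-2-en-1-ol | C=CC(O)c1ccc(OC)c(OC)c1 | intermediate
8 | (S)-1-(3,4-dimethoxyphenyl)prop-2-en-1-ol | O[C@@H](C=C)c1ccc(OC)c(OC)c1 | intermediate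
9 | sodium (S)-1-(3,4-dimethoxyphenyl)prop-2-en-1-olate (not isolated) | [Na+].[O-][C@@H](C=C)c1ccc(OC)c(OC)c1 | intermediate
10 | 4-[(1S)-1-{[3-(3,4-dimethoxyphenyl)prop-2-yn-1-yl]oxy}prop-2-en-1-yl]-1,2-dimethoxybenzene | COc1ccc(C#CCO[C@@H](C=C)c2ccc(OC)c(OC)c2)cc1OC | intermediate
11 | 2-[(R)-(3,4-dimethoxyphenyl){[3-(3,4-dimethoxyphenyl)prop-2-yn-1-yl]oxy}methyl]oxirane, both oxirane epimers | COc1ccc(C#CCO[C@@H](C2CO2)c2ccc(OC)c(OC)c2)cc1OC | intermediate
12 | Cp2Ti(Cl) alkoxide of alcohol 13, tetravalent titanium, alkene isomer mixture (not isolated) | [Cl-].[Ti+4].c1cc[cH-]c1.c1cc[cH-]c1.[O-]C[C@H]1C(=Cc2ccc(OC)c(OC)c2)CO[C@@H]1c1ccc(OC)c(OC)c1 | intermediate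
13 | [(2S,3R)-4-(3,4-dimethoxybenzylidene)-2-(3,4-dimethoxyphenyl)tetrahydrofuran-3-yl]methanol, 2,3-trans, alkene isomer mixture | OC[C@H]1C(=Cc2ccc(OC)c(OC)c2)CO[C@@H]1c1ccc(OC)c(OC)c1 | intermediate
14 | [(2S,3R,4R)-4-(3,4-dimethoxybenzyl)-2-(3,4-dimethoxyphenyl)tetrahydrofuran-3-yl]methanol, 2,3-trans-3,4-cis | OC[C@H]1[C@@H](Cc2ccc(OC)c(OC)c2)CO[C@@H]1c1ccc(OC)c(OC)c1 | intermediate
15 | angelic acid ((Z)-2-methylbut-2-enoic acid) | C/C=C(/C)C(=O)O | starting material
16 | leoligin, [(2S,3R,4R)-4-(3,4-dimethoxybenzyl)-2-(3,4-dimethoxyphenyl)tetrahydrofuran-3-yl]methyl (Z)-2-methylbut-2-enoate | C/C=C(/C)C(=O)OC[C@H]1[C@@H](Cc2ccc(OC)c(OC)c2)CO[C@@H]1c1ccc(OC)c(OC)c1 | target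

**Total step count:** 9
**Longest linear sequence:** 7 (steps 3 to 9, from veratraldehyde); steps 1 and 2 form the side branch.

**Steps most likely to fail**

1. Step 7.
- Risk: capture of the C3 radical by a second titanium centre with loss of titanium oxide (net deoxygenation), or chloride opening of the oxirane by the Lewis-acidic salts, may compete with the fairly slow addition to an alkyne. The trans preference at C3 may also be incomplete.
- Fallback: it sets out from 11. The alkyne is semi-hydrogenated (H2, Pd/CaCO3 poisoned with Pb(OAc)2, quinoline, EtOAc) to the (Z)-cinnamyl ether epoxide F1, whose styrene-type double bond takes up alkyl radicals faster than an alkyne. Cp2TiCl (Cp2TiCl2, Zn, THF) then drives a 5-exo-trig closure. The benzylic C7' radical is reduced by a second Cp2TiCl and protonated in the quench. The cis preference of 1-substituted 5-hexenyl radical closures should place C9 and C7' on the same face. The fallback comes back to the route at 14 and makes step 8 unnecessary.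

2. Step 8.
- Risk: anchoring of the free hydroxyl on the metal surface may deliver hydrogen from the hydroxymethyl face (poor facial selectivity). The double bond may migrate into the ring before reduction, or the benzylic C2–O1 bond may be hydrogenolysed.
- Fallback: it sets C4 by hydroboration instead and sets out from 8.
  - Alkylation with propargyl bromide (NaH, THF) gives the (S)-propargyl ether F2.
  - Buffered mCPBA gives the epoxide F3.
  - Cp2TiCl closes it in the same 5-exo-dig manner to the 4-methylidene tetrahydrofuran alcohol F4.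
  - TBSCl and imidazole give the silyl ether F5.
  - 9-BBN adds from the face opposite the C3 arm to give the B-alkyl borane F6.
  - A B-alkyl Suzuki–Miyaura coupling with 1 (PdCl2(dppf), aq. K3PO4, THF/DMF) gives the benzylated silyl ether F7.
  - TBAF brings the sequence back to the route at 14.

3. Step 6.
- Risk: the monosubstituted, inductively deactivated alkene may be oxidised sluggishly. This leaves time for attack on the electron-rich alkyne or arenes and for acid-induced ionisation of the benzylic ether.
- Fallback: it sets out from 10. The terminal alkene is dihydroxylated (OsO4 cat., NMO, acetone/H2O, conditions under which alkynes react far more slowly) to the diol F8. The primary hydroxyl is sulfonylated selectively (TsCl, Bu2SnO cat., Et3N, CH2Cl2) to the monotosylate F9. K2CO3 in MeOH then closes the oxirane, and the fallback comes back to the route at 11.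

**Further compounds**
F1 | step 7 | 2-[(R)-(3,4-dimethoxyphenyl){[(2Z)-3-(3,4-dimethoxyphenyl)prop-2-en-1-yl]oxy}methyl]oxirane, both oxirane epimers | COc1ccc(/C=C\CO[C@@H](C2CO2)c2ccc(OC)c(OC)c2)cc1OC
F2 | step 8 | 1,2-dimethoxy-4-[(1S)-1-(prop-2-yn-1-yloxy)prop-2-en-1-yl]benzene | C#CCO[C@@H](C=C)c1ccc(OC)c(OC)c1
F3 | step 8 | 2-[(R)-(3,4-dimethoxyphenyl)(prop-2-yn-1-yloxy)methyl]oxirane, both oxirane epimers | C#CCO[C@@H](C1CO1)c1ccc(OC)c(OC)c1
F4 | step 8 | [(2S,3R)-2-(3,4-dimethoxyphenyl)-4-methylidenetetrahydrofuran-3-yl]methanol | OC[C@H]1C(=C)CO[C@@H]1c1ccc(OC)c(OC)c1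
F5 | step 8 | tert-butyldimethylsilyl ether of F4 | CC(C)(C)[Si](C)(C)OC[C@H]1C(=C)CO[C@@H]1c1ccc(OC)c(OC)c1
F6 | step 8 | B-alkyl-9-borabicyclo[3.3.1]nonane adduct of F5, CH2B on C4 cis to C9 | CC(C)(C)[Si](C)(C)OC[C@H]1[C@@H](CB2C3CCCC2CCC3)CO[C@@H]1c1ccc(OC)c(OC)c1
F7 | step 8 | tert-butyldimethylsilyl ether of 14 | CC(C)(C)[Si](C)(C)OC[C@H]1[C@@H](Cc2ccc(OC)c(OC)c2)CO[C@@H]1c1ccc(OC)c(OC)c1
F8 | step 6 | (3R)-3-(3,4-dimethoxyphenyl)-3-{[3-(3,4-dimethoxyphenyl)prop-2-yn-1-yl]oxy}propane-1,2-diol, both C2 epimers | COc1ccc(C#CCO[C@@H](C(O)CO)c2ccc(OC)c(OC)c2)cc1OC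
F9 | step 6 | primary p-toluenesulfonate of F8 | COc1ccc(C#CCO[C@@H](C(O)COS(=O)(=O)c3ccc(C)cc3)c2ccc(OC)c(OC)c2)cc1OC
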